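1. The stirred vessels south-west, north-east and east held the same charges: south-west was fed its starting complex, north-east its incoming ligand, and east had both from the start.

| setting | Friday's | Wednesday's | Saturday's | south-west | north-east | east |
|---|---|---|---|---|---|---|
| starting complex | 0.20 M | 0.13 M | 0.30 M | 0.20 M (fed, over 30 h) | 0.20 M | 0.20 M |
| incoming ligand | 0.40 M | 0.40 M | 0.40 M | 0.400 M | 0.400 M (fed, over 30 h) | 0.400 M |
| remark | run made earlier | run made earlier | run made earlier | all else is in the flask from the start; the feed brings no volume worth counting | all else is in the flask from the start; the feed brings no volume worth counting | everything together at the start |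
| time |  |  |  | 40 h | 40 h | 40 h |

- Friday's (time / h: complex with three exchanged / %, complex with two exchanged / %, starting complex / %): 3.00: 3.3, 7.7, 47.6; 5.00: 5.2, 10.4, 35.5; 8.00: 8.2, 13.5, 28.3; 12.0: 12.7, 15.2, 22.0; 15.0: 14.9, 14.6, 20.6; 25.0: 19.8, 18.8, 15.8; 40.0: 24.9, 18.3, 12.4
- Wednesday's (time / h: complex with three exchanged / %, complex with two exchanged / %, starting complex / %): 6.00: 10.6, 14.3, 30.0; 15.0: 22.8, 16.9, 14.6; 20.0: 26.9, 19.3, 11.4; 30.0: 36.9, 16.1, 6.9; 40.0: 44.6, 16.2, 5.9; 50.0: 49.8, 13.9, 2.9
- Saturday's (time / h: complex with three exchanged / %, complex with two exchanged / %, starting complex / %): 6.00: 5.1, 8.5, 39.3; 15.0: 8.2, 12.9, 30.2; 20.0: 8.5, 13.0, 27.6; 30.0: 12.6, 13.2, 24.2; 40.0: 13.0, 12.5, 23.4; 50.0: 13.6, 14.5, 21.7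

(scatter of a reading: 1 percentage point)

- the earlier runs were read with a standard deviation of 1 percentage point

- the flask with the highest amount of complex with three exchanged, in percent of the starting complex charged ("all alike" if they lie within 1.5 percentage points) (south-west / north-east / east / all alike)
- final complex with three exchanged, as a percentage of the starting complex charged, in south-west
- final complex with three exchanged, as a percentage of the starting complex charged, in north-east
- final complex with three exchanged, as a percentage of the starting complex charged, in east

2. I took the loss of starting complex to be proportional to it and to the incoming ligand present. Integration gave a closed form: the natural logarithm of charged over left, which I called the clock, equals a rate constant times the time-integral of incoming ligand. If later steps feel that same incoming ligand, flasks with all starting complex in from the start should match at equal clocks. Friday's run left 12.4% at 40.0 h, a clock of 2.09. With its 24.9% of complex with three exchanged, that reading gave 0.0571; I called this fraction over the squared clock the clock yield. The square was my empirical choice, not a derivation: at 25.0 h the same number gave 19.5% against Friday's reading of 19.8%.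

3. Wednesday's run looks nearly the same but had 3.08 incoming ligand per starting complex against Friday's 2.00. So at 40.0 h its clock stood further on, at 2.83. The clock yield gave 45.8% for it, and the reading was 44.6%.

4. East repeated Friday's recipe, so I expected 24.9%. A steady feed arrives on average at half its duration, so by my estimate the fed charge had on average 25.0 h in the flask, shorter than 40 h. Friday's reading at that time was 19.8%, so I put both fed flasks near it, behind east. The forecast differed: south-west first, with 26.5% in south-west, 22% in north-east and 25% in east. In its words: “South-west leads, but only modestly over east.”

5. The steps behind the flasks, with their constants, were: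

    starting complex + incoming ligand → leaving ligand + complex with one exchanged (k = 0.0160 M⁻¹ min⁻¹)
    complex with two exchanged + incoming ligand → leaving ligand + complex with three exchanged (k = 0.0190 M⁻¹ min⁻¹)
    complex with one exchanged + incoming ligand → leaving ligand + complex with two exchanged (k = 0.00830 M⁻¹ min⁻¹)
    incoming ligand ⇌ dormant form (K = 2.20, k = 0.00220 min⁻¹)
    complex with two exchanged → over-reaction product (k = 1.80 × 10⁻⁵ min⁻¹)

East led with 26.1%, against 17.0% in south-west and 19.0% in north-east. North-east left 16% of its starting complex, and the clock yield gave 18.6% against its 19.0%; east at 10 h left 25.3%, giving 10.8% against 10.9%. In east at 2.03 h, incoming ligand had a forward half-life of 5.3 h toward dormant form, shorter than the 19 h by exchange on complex with one exchanged. At 40 h, dormant form held 33.1% of the ligand charge in south-west and 16.1% in east.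

The readings come from a simulation from invented constants, and the scatter is random.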